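**Retrosynthetic overview**
The target has one ring, a γ-lactone numbered O1, C2 (C=O), C3 (=CH2), C4 (CO2H) and C5 (13-acetoxytridecyl chain), with C4 and C5 trans, (4S,5R).
The strategy rests on one feature. The sp2 carbon C3 with its exocyclic CH2 lies next to C4, whose only side arm is a single oxidised carbon. This is the pattern left when a C4 radical with a β-oxygen adds to the inner carbon of an alkyne, and O1–C2 is then the O–CH2 of a propargyl ether.
Two oxidations are taken back: C2=O to the allylic, O1-bound CH2 (CrO3·2py) and CO2H to CH2OH. This gives a 3-(hydroxymethyl)-4-methylideneoxolane.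
The key disconnection is C3–C4, which also opens the only ring: Cp2TiCl opens a terminal epoxide and the radical closes 5-exo-dig onto the propargyl ether. The oxolane is therefore made first and becomes the lactone in the last step.
The epoxy propargyl ether comes from 1,14-tetradecanediol, vinylmagnesium bromide and propargyl bromide. C5 is set by a Sharpless kinetic resolution, and C4 is set by C5 during ring closure.

Key step: step 8

Remark 1: the lactone numbering above is also used for the acyclic precursors.
Remark 2: the silyl group is exchanged for the final acetate before the radical step. α-Methylene lactone acids of this type are prone to base-induced migration of the double bond into the ring, so fluoride and amine/anhydride treatment are kept away from the finished lactone.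
Remark 3: in the SMILES of titanium species the η5-cyclopentadienyl rings are drawn as σ-bonded C5H5 groups.

**Step 1**
Reactants: 1 tetradecane-1,14-diol
Product: 2 14-[(tert-butyldiphenylsilyl)oxy]tetradecan-1-ol
Conditions: 1 (3 equiv), TBDPSCl (1 equiv), imidazole, DMF–THF, rt; excess 1 recovered
Reagents that add atoms: tert-butyl(chloro)diphenylsilane (TBDPSCl), CC(C)(C)[Si](Cl)(c1ccccc1)c1ccccc1
Why: Statistical monosilylation (silyl ether formation) of the symmetrical diol used in excess should keep the bis-ether low, and the apolar, UV-active mono-ether separates easily from the polar diol.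

**Step 2**
Reactants: 2 14-[(tert-butyldiphenylsilyl)oxy]tetradecan-1-ol
Product: 3 14-[(tert-butyldiphenylsilyl)oxy]tetradecanal
Conditions: TEMPO (10 mol %), PhI(OAc)2 (1.1 equiv), CH2Cl2, rt
Reagents that add atoms: none
Why: The TEMPO/PhI(OAc)2 oxoammonium oxidation of a primary alcohol stops at the aldehyde when water is absent and leaves the silyl ether untouched.

**Step 3**
Reactants: 3 14-[(tert-butyldiphenylsilyl)oxy]tetradecanal; 4 vinylmagnesium bromide
Product: 6 rac-16-[(tert-butyldiphenylsilyl)oxy]hexadec-1-en-3-ol, via bromomagnesium alkoxide 5 (not isolated)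
Conditions: 4 (1.2 equiv, THF), THF, −78 → 0 °C; aq NH4Cl
Reagents that add atoms: vinylmagnesium bromide (4), C=C[Mg]Br
Why: Grignard 1,2-addition to an unhindered aldehyde is reliable, and because there is no facial bias the future C5 carbinol forms as the racemate that step 4 resolves.

**Step 4**
Reactants: 6 rac-16-[(tert-butyldiphenylsilyl)oxy]hexadec-1-en-3-ol
Product: 7 (1R)-14-[(tert-butyldiphenylsilyl)oxy]-1-[(2S)-oxiran-2-yl]tetradecan-1-ol
Conditions: Ti(OiPr)4 (15 mol %), D-(−)-diisopropyl tartrate (20 mol %), t-BuOOH (0.45 equiv, decane), 4 Å MS, CH2Cl2, −20 °C; chromatography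
Reagents that add atoms: tert-butyl hydroperoxide, CC(C)(C)OO
Why: In the Sharpless kinetic resolution with the D-(−)-tartrate the (R)-alcohol is the fast-reacting enantiomer and should give the erythro epoxy alcohol, while less than half an equivalent of oxidant keeps the slow (S)-alcohol out of the product, so C5 is fixed as R.

**Step 5**
Reactants: 7 (1R)-14-[(tert-butyldiphenylsilyl)oxy]-1-[(2S)-oxiran-2-yl]tetradecan-1-ol; 8 propargyl bromide
Product: 10 tert-butyl{[(14R)-14-[(2S)-oxiran-2-yl]-14-(prop-2-yn-1-yloxy)tetradecyl]oxy}diphenylsilane, via sodium alkoxide 9 (not isolated)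
Conditions: 8 (1.5 equiv), Bu4NI (10 mol %), THF, 0 °C, then NaH (1.3 equiv), 0 °C → rt
Reagents that add atoms: propargyl bromide (8), C#CCBr
Why: In this Williamson ether synthesis the alkoxide forms in aprotic THF with the reactive propargylic halide already present, so O-alkylation should outrun Payne migration, and the C5–O bond is not broken so the configuration is kept.

**Step 6**
Reactants: 10 tert-butyl{[(14R)-14-[(2S)-oxiran-2-yl]-14-(prop-2-yn-1-yloxy)tetradecyl]oxy}diphenylsilane
Product: 11 (14R)-14-[(2S)-oxiran-2-yl]-14-(prop-2-yn-1-yloxy)tetradecan-1-ol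
Conditions: Bu4NF (1.2 equiv), THF, 0 °C → rt
Reagents that add atoms: none
Why: Fluoride-induced desilylation is driven by the strong Si–F bond, and at room temperature it should not touch the terminal epoxide, the propargyl ether or the alkyne.

**Step 7**
Reactants: 11 (14R)-14-[(2S)-oxiran-2-yl]-14-(prop-2-yn-1-yloxy)tetradecan-1-ol
Product: 12 (14R)-14-[(2S)-oxiran-2-yl]-14-(prop-2-yn-1-yloxy)tetradecyl acetate
Conditions: Ac2O (1.5 equiv), pyridine, DMAP (5 mol %), CH2Cl2, 0 °C → rt
Reagents that add atoms: acetic anhydride, CC(=O)OC(C)=O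
Why: DMAP-catalysed acylation of the only free hydroxyl installs the acetate of the target at a stage where no base-sensitive group is present, and esters are inert to Cp2TiCl and to the later oxidants.

**Step 8**
Reactants: 12 (14R)-14-[(2S)-oxiran-2-yl]-14-(prop-2-yn-1-yloxy)tetradecyl acetate
Product: 15 13-[(2R,3R)-3-(hydroxymethyl)-4-methylideneoxolan-2-yl]tridecyl acetate, via titanoxy C4 radical 13 (not isolated), via alkenyltitanium alkoxide 14 (not isolated)
Conditions: Cp2TiCl2 (2.5 equiv), Zn dust (6 equiv), THF, rt, 1 h; green Cp2TiCl solution added over 2 h to 12 (0.02 M, THF), rt; 1 M HCl; chromatography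
Reagents that add atoms: none
Why: Cp2TiCl, a one-electron donor with trivalent titanium, binds the epoxide oxygen and cleaves the C4–O bond homolytically, which gives the secondary C4 radical 13 with a CH2OTi(Cl)Cp2 arm in preference to the primary radical from the other C–O bond. Radical 13 adds to the inner alkyne carbon, which forms C3–C4 and closes the oxolane ring (C4, C5, O1, C2, C3) in the 5-exo-dig mode; the vinyl radical is then trapped by a second Cp2TiCl (or takes hydrogen from THF) to give 14, and HCl protonates the C–Ti and O–Ti bonds to release the exocyclic methylene and the CH2OH group. The closest known reaction type is the Nugent–RajanBabu reductive epoxide opening with radical cyclisation, which is established for alkyne acceptors and for epoxy propargyl ethers. C4 is the only new stereocentre: the epoxide configuration vanishes in the planar radical, and in the chair-like transition state the C5 chain and the bulky titanoxymethyl arm both take pseudo-equatorial sites, which should favour the 4,5-trans (2R,3R) isomer, the minor cis isomer being removed by chromatography. The step needs ring closure to be faster than capture of 13 by a second titanium centre, which would end in loss of the β-titanoxy group and net deoxygenation to the alkene; the short oxygen-containing tether speeds the closure and slow addition of the reagent to dilute 12 keeps the titanium concentration low. The acetate, the ether linkages and the terminal alkyne C–H are not touched by the reagent.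

**Step 9**
Reactants: 15 13-[(2R,3R)-3-(hydroxymethyl)-4-methylideneoxolan-2-yl]tridecyl acetate
Product: 17 (2R,3S)-2-(13-acetoxytridecyl)-4-methylideneoxolane-3-carboxylic acid, via aldehyde 16 (not isolated)
Conditions: TEMPO (20 mol %), PhI(OAc)2 (2.5 equiv), CH2Cl2–H2O (2:1), rt
Reagents that add atoms: water, O
Why: The one-pot TEMPO/PhI(OAc)2–water oxidation takes the primary alcohol through the aldehyde hydrate to the acid in a nearly neutral medium, so the β,γ-unsaturated aldehyde is never isolated and has little chance to epimerise at C4 or to move its double bond into conjugation.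

**Step 10**
Reactants: 17 (2R,3S)-2-(13-acetoxytridecyl)-4-methylideneoxolane-3-carboxylic acid
Product: 18 (2R,3S)-2-(13-acetoxytridecyl)-4-methylidene-5-oxooxolane-3-carboxylic acid (target)
Conditions: CrO3 (15 equiv), pyridine (30 equiv), CH2Cl2, rt; Et2O, Celite, 1 M HCl wash
Reagents that add atoms: chromium trioxide, O=[Cr](=O)=O
Why: Allylic oxidation with CrO3·2py (Collins oxidation) is the known way from 3-methylideneoxolanes to α-methylene-γ-butyrolactones, because the C2–H bonds are both allylic and next to O1 and react first, whereas the C4–H is deactivated by the carboxyl group and both stereocentres and the acetate stay untouched.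

**Compound list**
1 | tetradecane-1,14-diol | OCCCCCCCCCCCCCCO | starting material
2 | 14-[(tert-butyldiphenylsilyl)oxy]tetradecan-1-ol | OCCCCCCCCCCCCCCO[Si](c1ccccc1)(c1ccccc1)C(C)(C)C | intermediate
3 | 14-[(tert-butyldiphenylsilyl)oxy]tetradecanal | O=CCCCCCCCCCCCCCO[Si](c1ccccc1)(c1ccccc1)C(C)(C)C | intermediate
4 | vinylmagnesium bromide | C=C[Mg]Br | starting material
5 | bromomagnesium alkoxide of 6 (racemic, not isolated) | C=CC(O[Mg]Br)CCCCCCCCCCCCCO[Si](c1ccccc1)(c1ccccc1)C(C)(C)C | intermediate
6 | rac-16-[(tert-butyldiphenylsilyl)oxy]hexadec-1-en-3-ol | C=CC(O)CCCCCCCCCCCCCO[Si](c1ccccc1)(c1ccccc1)C(C)(C)C | intermediate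
7 | (1R)-14-[(tert-butyldiphenylsilyl)oxy]-1-[(2S)-oxiran-2-yl]tetradecan-1-ol | O[C@H](CCCCCCCCCCCCCO[Si](c1ccccc1)(c1ccccc1)C(C)(C)C)[C@@H]1CO1 | intermediate
8 | propargyl bromide (3-bromoprop-1-yne) | C#CCBr | starting material
9 | sodium alkoxide of 7 (not isolated) | [Na+].[O-][C@H](CCCCCCCCCCCCCO[Si](c1ccccc1)(c1ccccc1)C(C)(C)C)[C@@H]1CO1 | intermediate
10 | tert-butyl{[(14R)-14-[(2S)-oxiran-2-yl]-14-(prop-2-yn-1-yloxy)tetradecyl]oxy}diphenylsilane | C#CCO[C@H](CCCCCCCCCCCCCO[Si](c1ccccc1)(c1ccccc1)C(C)(C)C)[C@@H]1CO1 | intermediate
11 | (14R)-14-[(2S)-oxiran-2-yl]-14-(prop-2-yn-1-yloxy)tetradecan-1-ol | C#CCO[C@H](CCCCCCCCCCCCCO)[C@@H]1CO1 | intermediate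
12 | (14R)-14-[(2S)-oxiran-2-yl]-14-(prop-2-yn-1-yloxy)tetradecyl acetate (precursor of the key step) | C#CCO[C@H](CCCCCCCCCCCCCOC(C)=O)[C@@H]1CO1 | intermediate
13 | secondary C4 radical with CH2OTi(Cl)Cp2 arm (not isolated) | C#CCO[C@H](CCCCCCCCCCCCCOC(C)=O)[CH]CO[Ti](Cl)(C1C=CC=C1)C1C=CC=C1 | intermediate
14 | cyclised alkenyltitanium titanium alkoxide (not isolated, alkene geometry open) | Cl[Ti](C1C=CC=C1)(C1C=CC=C1)C=C2CO[C@H](CCCCCCCCCCCCCOC(C)=O)[C@H]2CO[Ti](Cl)(C3C=CC=C3)C4C=CC=C4 | intermediate
15 | 13-[(2R,3R)-3-(hydroxymethyl)-4-methylideneoxolan-2-yl]tridecyl acetate (product of the key step) | C=C1CO[C@H](CCCCCCCCCCCCCOC(C)=O)[C@H]1CO | intermediate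
16 | 13-[(2R,3S)-3-formyl-4-methylideneoxolan-2-yl]tridecyl acetate (not isolated) | C=C1CO[C@H](CCCCCCCCCCCCCOC(C)=O)[C@H]1C=O | intermediate
17 | (2R,3S)-2-(13-acetoxytridecyl)-4-methylideneoxolane-3-carboxylic acid | C=C1CO[C@H](CCCCCCCCCCCCCOC(C)=O)[C@H]1C(=O)O | intermediate
18 | (2R,3S)-2-(13-acetoxytridecyl)-4-methylidene-5-oxooxolane-3-carboxylic acid | C=C1C(=O)O[C@H](CCCCCCCCCCCCCOC(C)=O)[C@H]1C(=O)O | target

Total step count: 10
Longest linear sequence: 10 steps (from 1)

**Steps most likely to fail**

**Step 8.** The C4 radical may be captured by a second titanium centre before the ring closes, after which the titanoxy group is lost and the epoxide is deoxygenated overall. Discrimination between the trans and cis modes of closure at C4 may also be weak. The fallback makes the same C4 radical without titanium, by Barton–McCombie-type fragmentation, so that no metal–oxygen bond sits β to the radical.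
- It sets out from 12. Acid-catalysed hydrolysis of the epoxide (cat. HClO4, THF–H2O, 0 °C → rt) should give the 1,2-diol F1. Any epimer at the new carbinol carbon is harmless because that centre becomes the radical.
- Selective silylation of the primary hydroxyl (TBDPSCl, imidazole, CH2Cl2, 0 °C) should give the primary silyl ether F2.
- 1,1'-Thiocarbonyldiimidazole (THF, 60 °C) should give the secondary imidazolylthiocarbonate F3.
- Slow addition of Bu3SnH and AIBN in refluxing toluene should release the radical. It closes 5-exo-dig with a still larger CH2OSi arm to steer the trans relation, and tin hydride reduces the vinyl radical to the cyclised silyl ether F4.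
- Bu4NF buffered with AcOH in THF then returns to the route at 15.

**Step 10.** The free carboxylic acid may stay bound to the chromium residues and be lost on work-up. Long contact with pyridine may also move the exocyclic double bond into the ring. The fallback reverses the order of the two oxidations, so that chromium meets a neutral substrate and the acid is made last in acidic medium.
- It sets out from 15. TBSCl and imidazole in CH2Cl2 should give the tert-butyldimethylsilyl ether F5.
- CrO3·2py in CH2Cl2 should give the silylated α-methylene lactone F6.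
- Aqueous HF in MeCN should give the hydroxymethyl lactone F7.
- Jones oxidation (CrO3, aq H2SO4, acetone, 0 °C) then returns to the route at 18.

**Step 4.** The monosubstituted alkene is epoxidised slowly, so over the long reaction time the slow enantiomer may leak into the product and lower its enantiopurity. The terminal epoxide may also be opened by alkoxide on titanium. The fallback takes the enantiopurity from the unreacted alcohol, whose purity rises with conversion, instead of from the product, whose purity falls with conversion.
- It sets out from 6. The resolution is run with Ti(OiPr)4, L-(+)-diisopropyl tartrate and t-BuOOH (0.6 equiv) beyond half conversion.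
- The (3R)-allylic alcohol F8 is recovered, while the (S)-alcohol is consumed as the enantiomeric epoxy alcohol F9, which is discarded.
- F8 is then epoxidised in the matched sense (Ti(OiPr)4, D-(−)-diisopropyl tartrate, t-BuOOH, 4 Å MS, CH2Cl2, −20 °C). Any residual (S)-alcohol stays behind in this faster reaction, which returns to the route at 7.

**Further compounds**
F1 | step 8 | (14R,15S)-15,16-dihydroxy-14-(prop-2-yn-1-yloxy)hexadecyl acetate | C#CCO[C@H](CCCCCCCCCCCCCOC(C)=O)[C@@H](O)CO
F2 | step 8 | (14R,15S)-16-[(tert-butyldiphenylsilyl)oxy]-15-hydroxy-14-(prop-2-yn-1-yloxy)hexadecyl acetate | C#CCO[C@H](CCCCCCCCCCCCCOC(C)=O)[C@@H](O)CO[Si](c1ccccc1)(c1ccccc1)C(C)(C)C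
F3 | step 8 | (14R,15S)-16-[(tert-butyldiphenylsilyl)oxy]-15-[(1H-imidazol-1-ylcarbonothioyl)oxy]-14-(prop-2-yn-1-yloxy)hexadecyl acetate | C#CCO[C@H](CCCCCCCCCCCCCOC(C)=O)[C@@H](OC(=S)n1ccnc1)CO[Si](c1ccccc1)(c1ccccc1)C(C)(C)C
F4 | step 8 | 13-[(2R,3R)-3-{[(tert-butyldiphenylsilyl)oxy]methyl}-4-methylideneoxolan-2-yl]tridecyl acetate | C=C1CO[C@H](CCCCCCCCCCCCCOC(C)=O)[C@H]1CO[Si](c2ccccc2)(c2ccccc2)C(C)(C)C
F5 | step 10 | 13-[(2R,3R)-3-{[(tert-butyldimethylsilyl)oxy]methyl}-4-methylideneoxolan-2-yl]tridecyl acetate | C=C1CO[C@H](CCCCCCCCCCCCCOC(C)=O)[C@H]1CO[Si](C)(C)C(C)(C)C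
F6 | step 10 | 13-[(2R,3R)-3-{[(tert-butyldimethylsilyl)oxy]methyl}-4-methylidene-5-oxooxolan-2-yl]tridecyl acetate | C=C1C(=O)O[C@H](CCCCCCCCCCCCCOC(C)=O)[C@H]1CO[Si](C)(C)C(C)(C)C
F7 | step 10 | 13-[(2R,3R)-3-(hydroxymethyl)-4-methylidene-5-oxooxolan-2-yl]tridecyl acetate | C=C1C(=O)O[C@H](CCCCCCCCCCCCCOC(C)=O)[C@H]1CO
F8 | step 4 | (3R)-16-[(tert-butyldiphenylsilyl)oxy]hexadec-1-en-3-ol | C=C[C@H](O)CCCCCCCCCCCCCO[Si](c1ccccc1)(c1ccccc1)C(C)(C)C
F9 | step 4 | (1S)-14-[(tert-butyldiphenylsilyl)oxy]-1-[(2R)-oxiran-2-yl]tetradecan-1-ol | O[C@@H](CCCCCCCCCCCCCO[Si](c1ccccc1)(c1ccccc1)C(C)(C)C)[C@H]1CO1
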